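Free base is the charge to follow in this flask, so the reckoning here is a balance of free base.

in all of them: electrophile 0.50 M
- south-east: free base 1.4 M; protonated nucleophile 0.50 M; run made earlier
- north-west: free base 2.2 M; protonated nucleophile 0.50 M; run made earlier
- flask: free base 1.00 M; protonated nucleophile 0.500 M; time 10 d

- south-east (time / d: electrophile / %, product / %): 1.04: 50.6, 50.1; 3.00: 25.8, 73.6; 5.00: 18.3, 81.3; 8.00: 10.9, 88.7
- north-west (time / d: electrophile / %, product / %): 2.08: 34.0, 65.9; 4.00: 21.1, 78.3; 6.00: 15.4, 84.6; 8.00: 11.4, 89.4

(standard deviation of a reading: 0.5 percentage points)

- part of the electrophile that has reacted at 10 d
- share of free nucleophile in free nucleophile and protonated nucleophile together, at 10 d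

- the analysis behind the earlier runs scatters by 0.5 percentage points, standard deviation
- the earlier runs do not show how much of nucleophile is bound; that part of a forecast is a guess

Assume that freeing the nucleophile takes one free base per protonated nucleophile, and that each coupling then sets free one acid for the base to take up. The flask's 100% is its base ceiling: the free base charged less the protonated nucleophile charged, as a part of the electrophile charged. The earlier runs stood higher than the flask, at 180% and 340%, and their electrophile at 8.00 d reads 10.9% and 11.4%, a gap of about the scatter.

In the first instants of the new flask, the freeing of the nucleophile is taken as fast, and on this balance it leaves 0.500 M of free base beside 0.50 M of electrophile. In the middle, coupling is taken as the slow step, and on this balance free base falls in step with electrophile. With the ceiling at the charge itself, this balance puts the free base left equal to the electrophile left. The earlier runs do not show how much nucleophile is bound, so that part of the reckoning is a guess.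

The forecast gives 89.5% reacted (86.5% to 91.5%) and 85% free (60% to 99%), and warns: “Some nucleophile may then stay protonated.”

The flask gives 89.8% reacted and 96.8% free, the latter 12 percentage points above the forecast.

    acid set free + free base ⇌ salt of the base, settled at all times (K = 61000 M⁻¹)
    nucleophile + acid set free ⇌ idle adduct, settled at all times (K = 280 M⁻¹)
    nucleophile + acid set free ⇌ protonated nucleophile, settled at all times (K = 120 M⁻¹)
    electrophile + nucleophile → acid set free + product (k = 0.00130 M⁻¹ min⁻¹)

At 100%, the flask holds 0.0562 M of free base beside 0.0509 M of electrophile at 10.0 d. The neighbour charged with 1.2 M of electrophile has a ceiling of 41.7%, and there 41.7% of its electrophile has reacted at 10.0 d. Free base is that neighbour's limiting reagent, the first charge to run out, with 0.42% left, and its share of free nucleophile stands at 68.0%.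

(All runs come from a simulation with constants of no real substance; noise was put on by code.)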